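Over the 8.0 d you will hold this isothermal flask, the first hours are the ones to watch, since they show how many chains are started and how far each one runs.

| flask | substrate | partner | initiator | radical scavenger | remark | time |
|---|---|---|---|---|---|---|
| north | 0.10 M | 0.105 M | 10 mM | 50 µM | the very flask that is asked about, followed so far |  |
| flask | 0.10 M | 0.105 M | 10 mM | 50 µM |  | 8.0 d |

- north (time / h: target / %, substrate / %): 2.00: 0, 98.5; 4.00: 3.2, 96.3; 6.00: 6.0, 93.3; 12.0: 13.0, 86.4; 25.0: 27.4, 72.1

(standard deviation of a reading: 1 percentage point)

- amount of target in the flask at 8.0 d, in percent of the substrate charged
- amount of substrate in the flask at 8.0 d, in percent of the substrate charged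

- what was read earlier has a scatter of 1 percentage point, one standard deviation

The north run is this same flask followed so far. Target reads 0% at 2.00 h, and between 4.00 h and 25.0 h it climbs by 0.0115 h⁻¹ as a fraction of the substrate charge. Traced back, that line starts at a delay of 1.22 h. Take this as the time the radical scavenger needs to stop one chain per molecule: 50 µM in that delay means chains start at F = 40.9 µM h⁻¹.

A chain repeats its cycle, so count turnovers. The chain length ν, target made per chain started, is the rate of target over F, which reads 28.2. It is a rough reading, since the delay rests on 3.2% with a scatter of 1 percentage point.

Now count what the flask needs. Held steady, as an estimate, F comes over 8.0 d to 7.85 mM of chains started, so consuming the charge takes 12.7 turnovers per chain. I take no law for the fall of ν from these scattered readings; as an assumption, my own reckoning lets it fall in step with substrate. Then the natural log of the charge over the substrate left is ν divided by that need, 2.21, which leaves 10.9%. The forecast says 87% target and 12% substrate, and adds: “Zero order would finish completely; stronger substrate dependence or faster initiator loss would leave more.”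

The flask gives 91.6% target and 6.88% substrate.

    initiator → 2 initiating radical (k = 0.00150 h⁻¹)
    substrate + initiating radical → capped initiator + first chain carrier (k = 13000 M⁻¹ s⁻¹)
    partner + first chain carrier → target + second chain carrier (k = 3.80 × 10⁶ M⁻¹ h⁻¹)
    substrate + second chain carrier → by-product + first chain carrier (k = 1.40 × 10⁶ M⁻¹ h⁻¹)
    first chain carrier → ended carrier (k = 2700 h⁻¹)
    2 second chain carrier → ended chains A (k = 3.00 × 10⁷ M⁻¹ s⁻¹)
    2 first chain carrier → ended chains B (k = 2.00 × 10⁶ M⁻¹ s⁻¹)
    second chain carrier + radical scavenger → ended chains C (k = 2.90 × 10⁷ M⁻¹ s⁻¹)

By the step with initiating radical, substrate has a half-life of 56 d at 1.95 d, longer than the 8.0 d of the run, and at 8.0 d the chain step with second chain carrier uses substrate 3.8 times as fast. Each capped initiator marks one chain started, so count turnovers as for the 28.2 read from the north run: by 8.00 d the flask has made 18.3 target per capped initiator, and a neighbour flask, charged with 0.0025 M of initiator and otherwise the same, 49.7.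

(The runs stem from a simulated flask on assumed constants; the scatter is artificial.)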